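The runs were computed for an exercise, and the scatter is random.

Reading the birch run at its first time, 4.00 h, I saw cD at 1.2% beside cE at 13.9%, so I treated D as a correction to E and reckoned that correction.

| flask | J | remark | time |
|---|---|---|---|
| birch | 1.5 M | run made earlier |  |
| flask | 3.0 M |  | 40 h |

- birch (time / h: D / %, E / %): 4.00: 1.2, 13.9; 6.00: 1.6, 22.3; 8.00: 5.0, 28.0; 15.0: 2.7, 39.2; 20.0: 4.0, 40.0; 30.0: 3.4, 45.6; 50.0: 3.8, 46.9

(each reading ± 1 percentage point)

1. share of D in D plus E at 1.0 h
2. share of D in D plus E at 40 h



In birch, cD + cE rose on average by 0.0378 h⁻¹ as a fraction of the charge up to the first reading, and the last two readings put its level near 49.9%. That slope, held straight, met that level at 13.2 h, which I read as the knee of the curve.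

I kept 0.0920 as ρ, the summed cD over the summed cE of the birch readings, a selectivity factor. As a share, ρ over one plus ρ, it gave 8.42%, with a scatter near 1 percentage point, so I put the level of D in birch near 4.20%. Birch has one charge, so carrying ρ to the flask at both times was my assumption that the two routes share an order.

The forecast gave 8% at 1.0 h and 8% at 40 h, a little below my share, on the ground that “D's share of D+E shows no trend beyond the noise”.

The flask gave 8.00% at 1.0 h and 8.00% at 40 h, so the forecast held.

G → D (k = 0.00200 min⁻¹); G → E (k = 0.0230 min⁻¹); G → Q (k = 0.0250 min⁻¹); J ⇌ Z (K = 0.590, k = 0.0530 min⁻¹); Z → X (k = 0.0130 min⁻¹); X → G (k = 0.0380 min⁻¹); J ⇌ L (K = 1.50, k = 0.140 min⁻¹) D and E both leave G, and the constant of G to D over the sum of the two constants is 8.00%. The flask also held Q at 49.7% after 40.0 h, and the passing of G into Q made no difference to the share at that time. Applied to the flask's E of 45.8% at that time, ρ gave me cD of 4.21%, and the flask held 3.98%.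

In the neighbour flask with 1.2 M of J, ρ on its E of 45.8% at 40.0 h gave cD of 4.21% and a share of 8.42%. That neighbour flask held 3.98% of D at that time, a share of 8.00%.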